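## The problem

Compound 18 is a glycerol 2-alkyl ether. Its C8 chain ends in a linear tetracycle made of one cyclohexane (ring A) and three cyclobutanes (rings B, C and D, counted outward from ring A).

Locants throughout are those of the open-chain precursor 12. C7 carries the chain; C6, C8 and C9 are the other CH2 groups of ring A. C5/C10 form the A/B fusion, C4/C11 the B/C fusion, C3/C12 the C/D fusion, and C2/C13 are the two CH2 groups of ring D.

Six of the seven stereocentres (C3, C4, C5, C10, C11, C12) are contiguous ladder CH groups. All ring fusions are cis and neighbouring rings are anti, so these centres can only be set relative to one another, by the way each cyclobutane is closed.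

The seventh stereocentre, C7 (S), has the chain cis to ring B. It can be bought as a single enantiomer, but it lies 1,3 to C5 and 1,4 to C10 and cannot be expected to steer them. The C7-to-ladder relationship is therefore the hard stereochemical question.

The fused cyclobutanes are highly strained. They will not survive strong heating, carbocations or long-lived radicals beside the rings, or low-valent metals that insert into strained C–C bonds. Everything after ladder formation must be mild, and the 1,3-diol has to stay masked until the end.

The enabling feature is that each rail, C2–C3–C4–C5 and C13–C12–C11–C10, is a four-carbon unit that can be written as a 1,3-diene. Ring A joins the two rails at C5 and C10 through the four sp3 carbons C6–C9. Four rungs (C5–C10, C4–C11, C3–C12, C2–C13) stitched between two tethered dienes therefore close rings A, B, C and D together. The C5–C10 rung is also the double bond of a cyclohex-3-ene, which is how C7 can be bought.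

## Retrosynthesis

**18 from 17.** The only cut is the acetal C–O bonds. The diol is released last from acetonide 17 with dilute aqueous acid, which a saturated ladderane tolerates.

**17 from 15 and 14.** The C2–C1 and C13–C14 bonds are cut: two carboxyl groups are added retrosynthetically to the ring D CH2 carbons. Leaving C2 and C13 as bare vinyl termini was weighed and set aside. Once the dienes have reacted, only two isolated vinyl groups would remain, with no chromophore a sensitiser can reach and nothing but the rule of five to guide their closure, which points to the crossed product. Ester termini keep an excitable acrylate at that stage and stabilise the radicals at C2 and C13, which favours the straight closure. The price is two steps (saponification to 15, twofold Barton decarboxylation to 17). The configuration at C2 and C13 is irrelevant because both centres are erased.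

**14 from 12 (through 13).** All four rungs are cut: C5–C10, C4–C11, C3–C12 and C2–C13. This removes four rings and eight stereocentres in one operation and leaves an acyclic tetraene diester with a single stereocentre. The forward reaction has to stitch two tethered (2E,4E)-dienoates rung by rung. This is the step that carries the plan and the one that is not yet known chemistry.

**12 from 10 and 11.** The C4=C5 and C10=C11 double bonds are cut. A twofold vinylogous Horner–Wadsworth–Emmons reaction of dialdehyde 10 with phosphonate 11 installs both complete dienoate arms in one step with E geometry. This is shorter than two rounds of two-carbon homologation.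

**10 from 8.** The C5 and C10 aldehydes are rejoined as a ring alkene. Dialdehyde 10 is the ozonolysis product of 4-substituted cyclohexene 8, so the six carbons of ring A and C7 come from one ring. The key step later re-forms the C5–C10 bond that ozonolysis broke. The two arms differ by one CH2 exactly as the target requires.

**8 from 3 and 7.** The bond between the first and second chain carbons is cut. A copper-catalysed coupling of primary tosylate 3 with Grignard reagent 7 leaves C7 untouched. An olefination at the ring-bearing carbon would put C7 alpha to an aldehyde and risk epimerisation.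

**7 and 6 from 4 and 5.** The glycerol C2–O–CH2 ether bond is cut. Williamson alkylation of the 1,3-acetonide-protected glycerol 4 with excess dibromide 5 gives bromide 6, from which 7 is made in the flask.

**3 from 2 and 1.** Reduction of the commercial (S)-acid 1 gives alcohol 2, which is sulfonylated to 3. No stereocentre is made or disturbed.

## Roads not taken

**Alternative 1:** The cut is at the B/C and C/D fusion bonds of a chain-free tetracycle. In the forward sense the cis-fused cyclohexeno-cyclooctatriene A1 would equilibrate thermally by disrotatory 6π closure (C4–C11, ring B). Photochemical disrotatory 4π closure of the resulting cyclohexadiene (C3–C12) would then give the meso diene A2, with ring A a cyclohexene and ring D a cyclobutene.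

- Merits: both closures are orbital-symmetry controlled, so the cis fusions are guaranteed. A1 is a small hydrocarbon, and no chain stereocentre is present to produce a diastereomer mixture when the ladder forms.
- Weak points: the 6π equilibrium lies on the triene side and the triene absorbs the light too. Bicyclo[4.2.0]octadienes tend to fragment to an arene and an alkene. Orbital symmetry does not dictate the anti relationship of ring A to ring C.
- Further burden: A2 is meso. The chain would have to be attached to the ring A alkene enantioselectively and in the presence of the far more reactive cyclobutene, and both alkenes then reduced.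
- Comparison: in relative stereocontrol within the ladder and in freedom from a C7 diastereomer problem this road is better. The chosen plan sets against it that the chain and the absolute configuration are in place from the first step and that no selective chemistry on a fragile ladderene is needed.

**Alternative 2:** The cut is at the two ring D bonds C3–C2 and C12–C13. Dichloroketene would add thermally to the cyclobutene of the tricyclic alkene A3 (rings A, B and C, chain carried as a benzyl ether) to give dichlorocyclobutanone A4.

- Merits: ketene [2+2] addition to a strained alkene is thermal, exo-selective and predictable. Its regiochemistry is irrelevant here, and the C7-to-ladder relationship is already fixed in A3. As a single reaction it is more certain than the chosen key step.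
- Weak points: it makes only ring D. Rings A to C with five stereocentres need a separate multistep synthesis of A3. After A4 come dechlorination, removal of a ketone from a bicyclo[2.2.0]hexanone (a system prone to ring opening under forcing basic conditions), debenzylation and attachment of the glycerol unit.
- Comparison: the chosen plan sets brevity and convergence against the greater certainty of this road, and keeps ketene chemistry as its fallback.

**Alternative 3:** The cut is at one ring D bond, made by ring expansion. Base and heat would turn the housane tosylhydrazone A5 into a cyclopropylcarbene. A 1,2-shift of the cyclopropane bond to C3 or C12 would give the ring D ladderene A6, which needs only hydrogenation and acetonide removal.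

- Merits: cyclopropylcarbene-to-cyclobutene expansion is a known reaction type, and A6 carries the same acetonide chain as the chosen route.
- Weak points: the temperatures of carbene generation clash with the thermal lability of both the housane and the ladderene. Fragmentation of the carbene to an alkene and an alkyne competes. A5 presupposes the same tricyclic cyclobutene as Alternative 2 plus cyclopropanation and functional-group adjustment.
- Comparison: the end game after A6 is as short as that of the chosen plan. The chosen plan sets against it that four rings, not one, are made in the key step and that no high-temperature step touches a strained intermediate.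

Key step: step 7

Assumption: compounds 4 and 11 are taken as catalogue compounds. Compounds 13 to 18 are drawn as the ladder diastereomer with the chain cis to ring B.

## Route

Step 1
Reactants: 1 (S)-cyclohex-3-ene-1-carboxylic acid
Product: 2 (S)-cyclohex-3-en-1-ylmethanol
Conditions: LiAlH4, THF, 0 °C to rt
Reagents that add atoms: none
Why: Hydride reduction of a carboxylic acid to the primary alcohol; the stereocentre is not enolised under these conditions and the isolated ring alkene is inert to LiAlH4.

Step 2
Reactants: 2 (S)-cyclohex-3-en-1-ylmethanol
Product: 3 (S)-cyclohex-3-en-1-ylmethyl 4-methylbenzenesulfonate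
Conditions: TsCl, Et3N, DMAP (cat.), CH2Cl2, 0 °C to rt
Reagents that add atoms: 4-toluenesulfonyl chloride (TsCl), Cc1ccc(cc1)S(=O)(=O)Cl
Why: Sulfonylation of an unhindered primary alcohol; no bond to the stereocentre is touched.

Step 3
Reactants: 4 2,2-dimethyl-1,3-dioxan-5-ol; 5 1,7-dibromoheptane
Product: 6 5-[(7-bromoheptyl)oxy]-2,2-dimethyl-1,3-dioxane
Conditions: NaH, DMF, 0 °C; then 5 (3 equiv), n-Bu4NI (cat.), rt
Reagents that add atoms: none
Why: Williamson ether synthesis of a secondary alkoxide with a primary bromide; the excess of the dibromide suppresses double etherification and the surplus is recovered.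

Step 4
Reactants: 6 5-[(7-bromoheptyl)oxy]-2,2-dimethyl-1,3-dioxane; 3 (S)-cyclohex-3-en-1-ylmethyl 4-methylbenzenesulfonate
Product: 8 5-({8-[(1S)-cyclohex-3-en-1-yl]octyl}oxy)-2,2-dimethyl-1,3-dioxane, via Grignard reagent 7 (not isolated)
Conditions: 6, Mg, THF, 40 °C; then 3, Li2CuCl4 (3 mol %), THF, −20 °C to rt
Reagents that add atoms: none
Why: Copper-catalysed sp3–sp3 cross-coupling of a primary alkyl Grignard reagent with a primary tosylate (Kumada-type); the acetonide ether and the ring alkene are inert, and the stereocentre is one carbon away from the reacting centre.

Step 5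
Reactants: 8 5-({8-[(1S)-cyclohex-3-en-1-yl]octyl}oxy)-2,2-dimethyl-1,3-dioxane
Product: 10 (3S)-3-[8-(2,2-dimethyl-1,3-dioxan-5-yloxy)octyl]hexanedial, via ozonide 9 (not isolated)
Conditions: O3, CH2Cl2, NaHCO3, −78 °C; then PPh3, −78 °C to rt
Reagents that add atoms: ozone, [O-][O+]=O
Why: Ozonolysis with reductive work-up cleaves the only alkene to the 1,6-dialdehyde; C7 is beta and gamma to the two aldehydes and cannot epimerise, and the buffered cold conditions spare the acetonide and the ether C–H bonds.

Step 6
Reactants: 10 (3S)-3-[8-(2,2-dimethyl-1,3-dioxan-5-yloxy)octyl]hexanedial; 11 triethyl 4-phosphonocrotonate [ethyl (2E)-4-(diethoxyphosphoryl)but-2-enoate]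
Product: 12 diethyl (2E,4E,7S,10E,12E)-7-[8-(2,2-dimethyl-1,3-dioxan-5-yloxy)octyl]tetradeca-2,4,10,12-tetraenedioate
Conditions: 11 (2.4 equiv), LiN(SiMe3)2, THF, −78 °C; then 10, −78 to 0 °C
Reagents that add atoms: none
Why: Twofold vinylogous Horner–Wadsworth–Emmons olefination; the stabilised phosphonate anion reacts at its alpha carbon and gives the new C4=C5 and C10=C11 bonds with E geometry, and slow addition of the dialdehyde to excess anion at low temperature outruns its aldol self-condensation.

Step 7
Reactants: 12 diethyl (2E,4E,7S,10E,12E)-7-[8-(2,2-dimethyl-1,3-dioxan-5-yloxy)octyl]tetradeca-2,4,10,12-tetraenedioate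
Product: 14 ladder diester (rings A to D closed; CO2Et on C2 and C13 cis and exo; chain cis to ring B), via half-closed bis-acrylate 13 (not isolated)
Conditions: hν (300 nm), acetone/MeCN (1:4), 2 mM, degassed, −20 °C
Reagents that add atoms: none
Why: Proposed new method: acetone-sensitised triplet energy transfer to one (2E,4E)-dienoate of 12 gives a diene triplet whose C5 end adds to C10 of the other arm in a chair-like 6-exo mode (ring A), the two ester-stabilised allyl radicals so formed collapse at C4–C11 to the cyclobutane of ring B (13), and renewed sensitisation of one of the two acrylate arms of 13, which now sit cis on ring B, joins C3 to C12 and then C2 to C13 to close rings C and D as a bicyclo[2.2.0]hexane; the closest known reaction types are the template-directed double [2+2] photodimerisation of stacked ester- or aryl-terminated 1,3-dienes to [3]-ladderanes and the sensitised intramolecular [2+2] cycloaddition of dienes, and the unproven element is that a flexible four-carbon tether takes the place of the rigid template. Ring A therefore closes by radical-type 6-exo-trig attack, ring B by 1,4-diradical recombination, ring C by coupling of the two acrylate beta carbons and ring D by recombination of the two alpha-ester radicals. C5 and C10 should come out cis because a four-membered ring closes far more easily onto a cis- than onto a trans-1,2-disposed pair of radicals; C4 and C11 carry their arms anti to ring A and cis to each other when the two E-configured s-trans dienoates close in register, the geometry favoured while the arms stay stacked; C3 and C12 are set by bonding on the exo face of ring B, which gives the anti ladder; C2 and C13 form cis and exo but are erased in step 9. The ester termini are what make the second half defensible: they leave a sensitisable chromophore once the dienes are spent, and by stabilising radicals at C2 and C13 they favour the straight C3–C12 closure over the crossed, rule-of-five closure that an unactivated 1,5-diene would follow. The one selectivity the substrate cannot secure is the face of ring A on which the ladder grows, because the equatorial chain at C7 fits both chair-like transition states equally well; both ladder diastereomers are expected in similar amounts and 14 would be separated from its epimer at this polar diester stage. Low temperature protects the cis-divinylcyclobutane 13 from Cope rearrangement and high dilution suppresses intermolecular cycloaddition.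

Step 8
Reactants: 14 ladder diester
Product: 15 ladder diacid (CO2H on C2 and C13)
Conditions: LiOH, THF/MeOH/H2O, 40 °C; then dilute HCl to pH 4, 0 °C
Reagents that add atoms: lithium hydroxide, [Li+].[OH-]
Why: Ester saponification; any epimerisation at C2 or C13 is harmless because both centres are removed in the next step, and the brief cold acidification spares the acetonide.

Step 9
Reactants: 15 ladder diacid
Product: 17 5-({8-[tetracyclo[6.4.0.0^2,7.0^3,6]dodecan-10-yl]octyl}oxy)-2,2-dimethyl-1,3-dioxane (acetonide of the target), via bis-thiohydroxamate ester 16 (not isolated)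
Conditions: N-hydroxypyridine-2-thione, N,N'-diisopropylcarbodiimide, DMAP (cat.), CH2Cl2, 0 °C, dark; then t-BuSH (excess), hν (visible), 0 °C
Reagents that add atoms: none
Why: Twofold Barton reductive decarboxylation, a known way to strip carboxyl groups from strained cage and cyclobutane acids; the secondary cyclobutyl radicals at C2 and C13 are trapped by the thiol at high concentration before ring opening, and the neutral activation spares the acetonide.

Step 10
Reactants: 17 acetonide of the target
Product: 18 2-({8-[tetracyclo[6.4.0.0^2,7.0^3,6]dodecan-10-yl]octyl}oxy)propane-1,3-diol (target)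
Conditions: 1 M aq. HCl, THF, rt
Reagents that add atoms: none
Why: Acid-catalysed hydrolysis of the isopropylidene acetal; the saturated ladder has no group that reacts with dilute acid at room temperature.

## Compound list

1 | (S)-cyclohex-3-ene-1-carboxylic acid | OC(=O)[C@H]1CCC=CC1 | starting material
2 | (S)-cyclohex-3-en-1-ylmethanol | OC[C@H]1CCC=CC1 | intermediate
3 | (S)-cyclohex-3-en-1-ylmethyl 4-methylbenzenesulfonate | Cc1ccc(cc1)S(=O)(=O)OC[C@H]1CCC=CC1 | intermediate
4 | 2,2-dimethyl-1,3-dioxan-5-ol | CC1(C)OCC(O)CO1 | starting material
5 | 1,7-dibromoheptane | BrCCCCCCCBr | starting material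
6 | 5-[(7-bromoheptyl)oxy]-2,2-dimethyl-1,3-dioxane | CC1(C)OCC(CO1)OCCCCCCCBr | intermediate
7 | [7-(2,2-dimethyl-1,3-dioxan-5-yloxy)heptyl]magnesium bromide | CC1(C)OCC(CO1)OCCCCCCC[Mg]Br | intermediate (not isolated)
8 | 5-({8-[(1S)-cyclohex-3-en-1-yl]octyl}oxy)-2,2-dimethyl-1,3-dioxane | CC1(C)OCC(CO1)OCCCCCCCC[C@H]1CCC=CC1 | intermediate
9 | ozonide of 8: (3S)-3-[8-(2,2-dimethyl-1,3-dioxan-5-yloxy)octyl]-7,8,9-trioxabicyclo[4.2.1]nonane, mixture at the two acetal carbons | CC1(C)OCC(CO1)OCCCCCCCC[C@H]1CCC2OOC(C1)O2 | intermediate (not isolated)
10 | (3S)-3-[8-(2,2-dimethyl-1,3-dioxan-5-yloxy)octyl]hexanedial | CC1(C)OCC(CO1)OCCCCCCCC[C@H](CC=O)CCC=O | intermediate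
11 | triethyl 4-phosphonocrotonate, ethyl (2E)-4-(diethoxyphosphoryl)but-2-enoate | CCOC(=O)/C=C/CP(=O)(OCC)OCC | starting material
12 | diethyl (2E,4E,7S,10E,12E)-7-[8-(2,2-dimethyl-1,3-dioxan-5-yloxy)octyl]tetradeca-2,4,10,12-tetraenedioate | CC1(C)OCC(CO1)OCCCCCCCC[C@H](C/C=C/C=C/C(=O)OCC)CC/C=C/C=C/C(=O)OCC | intermediate (key-step precursor)
13 | half-closed bis-acrylate: cis-fused bicyclo[4.2.0]octane (rings A and B) with (E)-CH=CH-CO2Et arms on C4 and C11, mutually cis and anti to ring A; octyl ether chain on C7 (S) cis to ring B | CC1(C)OCC(CO1)OCCCCCCCC[C@H]1CC[C@@H]2[C@H](C1)[C@@H](/C=C/C(=O)OCC)[C@H]2/C=C/C(=O)OCC | intermediate (not isolated)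
14 | ladder diester: 5-({8-[4,5-bis(ethoxycarbonyl)tetracyclo[6.4.0.0^2,7.0^3,6]dodecan-10-yl]octyl}oxy)-2,2-dimethyl-1,3-dioxane; all ring fusions cis, neighbouring rings anti, esters cis and exo, chain cis to ring B, chain carbon S | CC1(C)OCC(CO1)OCCCCCCCC[C@H]1CC[C@@H]2[C@H](C1)[C@H]1[C@@H]3[C@@H](C(=O)OCC)[C@@H](C(=O)OCC)[C@@H]3[C@@H]21 | intermediate (key-step product)
15 | ladder diacid: the 4,5-dicarboxylic acid corresponding to 14 | CC1(C)OCC(CO1)OCCCCCCCC[C@H]1CC[C@@H]2[C@H](C1)[C@H]1[C@@H]3[C@@H](C(O)=O)[C@@H](C(O)=O)[C@@H]3[C@@H]21 | intermediate
16 | bis(2-thioxopyridin-1(2H)-yl) ester of 15 | CC1(C)OCC(CO1)OCCCCCCCC[C@H]1CC[C@@H]2[C@H](C1)[C@H]1[C@@H]3[C@@H](C(=O)ON4C=CC=CC4=S)[C@@H](C(=O)ON4C=CC=CC4=S)[C@@H]3[C@@H]21 | intermediate (not isolated)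
17 | 5-({8-[tetracyclo[6.4.0.0^2,7.0^3,6]dodecan-10-yl]octyl}oxy)-2,2-dimethyl-1,3-dioxane; all ring fusions cis, neighbouring rings anti, chain cis to ring B, chain carbon S | CC1(C)OCC(CO1)OCCCCCCCC[C@H]1CC[C@@H]2[C@H](C1)[C@H]1[C@@H]3CC[C@@H]3[C@@H]21 | intermediate
18 | 2-({8-[tetracyclo[6.4.0.0^2,7.0^3,6]dodecan-10-yl]octyl}oxy)propane-1,3-diol; all ring fusions cis, neighbouring rings anti, chain cis to ring B, chain carbon S | OCC(CO)OCCCCCCCC[C@H]1CC[C@@H]2[C@H](C1)[C@H]1[C@@H]3CC[C@@H]3[C@@H]21 | target

## Step count and risks

Total: 10 steps. Longest linear sequence: 9 steps (1 → 2 → 3 → 8 → 10 → 12 → 14 → 15 → 17 → 18; step 3 is the side branch).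

**Step 7 (key step, proposed new method).** Several processes can divert the cascade:
- The excited dienoate may only isomerise about its double bonds and decay without bonding.
- The bis-allyl diradical may recombine at the wrong termini, giving a six- or eight-membered ring in place of ring B.
- The two acrylate arms of 13 may close in the crossed sense, or 13 may undergo Cope rearrangement if it warms.
- Facial selection relative to C7 should be absent, so at best half of the ladder material has the chain cis to ring B.

The fallback sets out from 8 and returns at 17, growing the ladder ring by ring on the intact cyclohexene with known reaction types: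
- Dichloroketene (Cl3CCOCl, Zn, Et2O) adds to the ring alkene of 8 to give dichlorocyclobutanone F1, which closes ring B. Regioisomers and both faces form; the regioisomers converge.
- Zn and NH4Cl in MeOH give cyclobutanone F2, TsNHNH2 gives tosylhydrazone F3, and a Shapiro reaction (LDA, then water) gives the ring B cyclobutene F4. The two face isomers are separated at this stage.
- Cyclopent-2-enone adds under irradiation (enone–alkene [2+2]) to the exo face of F4 to give cyclopentanone F5, in which ring C is in place.
- HCO2Et and NaH give hydroxymethylene ketone F6, and deformylative diazo transfer (TsN3, Et3N) gives diazoketone F7.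
- Photochemical Wolff rearrangement in MeOH contracts the five-membered ring to the ring D methyl ester F8. LiOH gives acid F9, and a single Barton decarboxylation under the conditions of step 9 gives 17.

The price is ten steps in place of five and the same lack of control over the ring A face.

**Step 9.** Anhydride formation from the cis-diacid can stall the second activation, and opening of the bicyclo[2.2.0]hexyl radical can compete with hydrogen transfer. The fallback sets out from 15 and returns at 17. Oxidative bis-decarboxylation of the vicinal diacid (Pb(OAc)4, pyridine, or at a platinum anode) gives the ring D ladderene F10, and hydrogenation (H2, Pd/C, EtOAc, rt) saturates it. This uses the cis-diacid productively and avoids a carbon radical that must wait for a hydrogen donor.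

**Step 6.** Base-induced aldol self-condensation of the 1,6-dialdehyde can outrun olefination, and E selectivity at the new double bonds can erode. The fallback sets out from 10 and returns at 12, using two rounds of neutral stabilised-ylide Wittig chemistry. Ph3P=CHCHO in toluene at 70 °C gives bis-enal F11, and Ph3P=CHCO2Et in CH2Cl2 at rt completes both dienoates.

**Step 4.** Displacement at the beta-branched tosylate may be slow, so that homocoupling and reduction of the Grignard reagent take over. The fallback sets out from 3 (with bromide 6) and returns at 8, reversing the polarity. PhSO2Na in DMF at 80 °C gives sulfone F12. Deprotonation (n-BuLi, THF, −78 °C) and alkylation with 6 give the alkylated sulfone F13. Reductive desulfonylation (Na(Hg), Na2HPO4, MeOH) gives 8.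

## Further compounds

F1 | step 7 | ring B dichlorocyclobutanone from 8 (one regioisomer and the face isomer with chain cis to ring B drawn) | CC1(C)OCC(CO1)OCCCCCCCC[C@H]1CC[C@@H]2[C@H](C1)C(=O)C2(Cl)Cl
F2 | step 7 | ring B cyclobutanone | CC1(C)OCC(CO1)OCCCCCCCC[C@H]1CC[C@@H]2[C@H](C1)C(=O)C2
F3 | step 7 | tosylhydrazone of F2 | CC1(C)OCC(CO1)OCCCCCCCC[C@H]1CC[C@@H]2[C@H](C1)C(=NNS(=O)(=O)c3ccc(C)cc3)C2
F4 | step 7 | ring B cyclobutene (cis-bicyclo[4.2.0]oct-7-ene with the chain) | CC1(C)OCC(CO1)OCCCCCCCC[C@H]1CC[C@@H]2[C@H](C1)C=C2
F5 | step 7 | cyclopentenone photoadduct (rings A, B, C and a cyclopentanone; cis,anti,cis; one regioisomer drawn) | CC1(C)OCC(CO1)OCCCCCCCC[C@H]1CC[C@@H]2[C@H](C1)[C@H]1[C@@H]3C(=O)CC[C@@H]3[C@@H]21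
F6 | step 7 | hydroxymethylene ketone | CC1(C)OCC(CO1)OCCCCCCCC[C@H]1CC[C@@H]2[C@H](C1)[C@H]1[C@@H]3C(=O)C(=CO)C[C@@H]3[C@@H]21
F7 | step 7 | alpha-diazoketone | CC1(C)OCC(CO1)OCCCCCCCC[C@H]1CC[C@@H]2[C@H](C1)[C@H]1[C@@H]3C(=O)C(=[N+]=[N-])C[C@@H]3[C@@H]21
F8 | step 7 | ring D methyl ester (either epimer at the ester carbon) | CC1(C)OCC(CO1)OCCCCCCCC[C@H]1CC[C@@H]2[C@H](C1)[C@H]1[C@@H]3C(C(=O)OC)C[C@@H]3[C@@H]21
F9 | step 7 | ring D carboxylic acid (either epimer at the acid carbon) | CC1(C)OCC(CO1)OCCCCCCCC[C@H]1CC[C@@H]2[C@H](C1)[C@H]1[C@@H]3C(C(O)=O)C[C@@H]3[C@@H]21
F10 | step 9 | ring D ladderene acetonide | CC1(C)OCC(CO1)OCCCCCCCC[C@H]1CC[C@@H]2[C@H](C1)[C@H]1[C@@H]3C=C[C@@H]3[C@@H]21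
F11 | step 6 | (2E,5S,8E)-5-[8-(2,2-dimethyl-1,3-dioxan-5-yloxy)octyl]deca-2,8-dienedial | CC1(C)OCC(CO1)OCCCCCCCC[C@H](C/C=C/C=O)CC/C=C/C=O
F12 | step 4 | (S)-[(cyclohex-3-en-1-ylmethyl)sulfonyl]benzene | O=S(=O)(C[C@H]1CCC=CC1)c1ccccc1
F13 | step 4 | alkylated sulfone (mixture at the sulfonyl carbon) | CC1(C)OCC(CO1)OCCCCCCCC(S(=O)(=O)c2ccccc2)[C@H]1CCC=CC1
A1 | alternative 1 | cis-bicyclo[6.4.0]dodeca-2,4,6,10-tetraene (meso) | C1=CC[C@H]2C=CC=CC=C[C@H]2C1
A2 | alternative 1 | meso tetracyclic diene (ring A cyclohexene, ring D cyclobutene) | C1=CC[C@@H]2[C@H](C1)[C@H]1[C@@H]3C=C[C@@H]3[C@@H]21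
A3 | alternative 2 | tricyclic ring C cyclobutene with benzyl ether chain | c1ccccc1COCCCCCCCC[C@H]1CC[C@@H]2[C@H](C1)[C@H]1C=C[C@@H]21
A4 | alternative 2 | ring D dichlorocyclobutanone (one regioisomer drawn) | c1ccccc1COCCCCCCCC[C@H]1CC[C@@H]2[C@H](C1)[C@H]1[C@@H]3C(=O)C(Cl)(Cl)[C@@H]3[C@@H]21
A5 | alternative 3 | housane carbaldehyde tosylhydrazone (configuration at the cyclopropane CH immaterial) | CC1(C)OCC(CO1)OCCCCCCCC[C@H]1CC[C@@H]2[C@H](C1)[C@H]1[C@@H]3C(C=NNS(=O)(=O)c4ccc(C)cc4)[C@@H]3[C@@H]21
A6 | alternative 3 | ring D ladderene acetonide | CC1(C)OCC(CO1)OCCCCCCCC[C@H]1CC[C@@H]2[C@H](C1)[C@H]1[C@@H]3C=C[C@@H]3[C@@H]21
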